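- Target ⇐ bicyclic 3-keto-19-ester with the C2 oxygen already in place, by redox and protecting-group steps only (C3 ketone reduced under direction of the C19 carbinol, C19 acetylated, C15 oxidised).
- Bicyclic keto ester ⇐ open-chain α-bromo β-keto ester in one radical cascade: the C4–C5 bond closes ring A first, the C9–C10 bond closes ring B last, and loss of a phenylsulfonyl group from C7 places the C7=C8 alkene.
- Enabling feature: C4 carries two carbonyl-level carbons (C3 of ring A and C19), so it can be a 1,3-dicarbonyl radical; the ring-B alkene C7=C8 starts at C8, the radical centre left by ring-B closure, so a leaving group on C7 fixes its position; C2 of ring A (oxygenated, 1,3 to both C4 and C10) is the only ring stereocentre that must exist beforehand.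
- Open chain ⇐ C3–C4 (malonate half-ester acylation), C1–C2 (asymmetric glycolate alkylation, sets C2) and C6–C7 (sulfone alkylation; the sulfone is the later leaving group), from (R)-citronellol (C7–C9, C11–C17), isoprene monoxide (C1, C5, C6, C10, C20), a silyloxyacetyl imide (C2, C3) and ethyl methylmalonate (C4, C18, C19).
- Stereoconvergence: the epimers at C4 and C7 of the open-chain precursor all collapse to one bicyclic product.

Key step: step 12

Remark on the chemistry: atom labels C1–C20 are the labdane positions of the target (ring A = C1–C5 and C10, ring B = C5–C10, C19 = oxygenated carbon on C4, C18 = methyl on C4, C20 = methyl on C10, C17 = methyl on C8, C16 = methyl on C13). Centres written without configuration (C7 and C4 of the open-chain compounds, C3 of 21) are epimer mixtures that are erased later. Compounds 11 and 16 are assumed to be purchasable.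

Step 1
Reactants: 1 (R)-citronellol
Product: 2 tert-butyldimethylsilyl ether of (R)-citronellol
Conditions: TBSCl, imidazole, CH2Cl2, 0 to 25 °C
Reagents that add atoms: tert-butyldimethylsilyl chloride, CC(C)(C)[Si](C)(C)Cl
Why: Standard silylation of a primary alcohol should protect the C15 oxygen for the organolithium, hydride and radical steps; no stereocentre is formed.

Step 2
Reactants: 2 tert-butyldimethylsilyl ether of (R)-citronellol
Product: 3 (2E,6R)-8-(tert-butyldimethylsilyloxy)-2,6-dimethyloct-2-en-1-ol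
Conditions: SeO2 (cat.), t-BuOOH, salicylic acid (cat.), CH2Cl2, 25 °C
Reagents that add atoms: tert-butyl hydroperoxide, CC(C)(C)OO (oxygen, relayed through SeO2)
Why: SeO2 allylic oxidation (ene reaction then 2,3-sigmatropic shift) is known to hydroxylate the (E)-methyl group of a trisubstituted gem-dimethyl alkene, which turns that methyl into C7 and fixes the (E)-C8=C9 geometry; no stereocentre is formed.

Step 3
Reactants: 3 (2E,6R)-8-(tert-butyldimethylsilyloxy)-2,6-dimethyloct-2-en-1-ol
Product: 5 (3R,6E)-1-(tert-butyldimethylsilyloxy)-3,7-dimethyl-8-(phenylsulfonyl)oct-6-ene, via allylic bromide 4 (not isolated)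
Conditions: CBr4, PPh3, CH2Cl2, 0 °C; then PhSO2Na, DMF, 25 °C
Reagents that add atoms: sodium benzenesulfinate, [Na+].[O-]S(=O)c1ccccc1; carbon tetrabromide, BrC(Br)(Br)Br (bromine of 4 only)
Why: Appel bromination of the primary allylic alcohol and SN2 S-alkylation of the sulfinate should give the primary allylic sulfone without allylic transposition, which makes C7 acidic for step 5; no stereocentre is formed.

Step 4
Reactants: 6 2-methyl-2-vinyloxirane
Product: 7 (E)-4-chloro-2-methylbut-2-en-1-ol
Conditions: TiCl4, CH2Cl2, −80 °C; aqueous work-up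
Reagents that add atoms: titanium tetrachloride, Cl[Ti](Cl)(Cl)Cl
Why: Lewis-acid-promoted SN2′-type opening of the vinyl epoxide by chloride is a known reaction of this epoxide and should give the (E)-1,4-chlorohydrin, which carries C1, C5, C6, C10 and C20 with the alkene geometry needed for the trans ring fusion; no stereocentre is formed.

Step 5
Reactants: 5 (3R,6E)-1-(tert-butyldimethylsilyloxy)-3,7-dimethyl-8-(phenylsulfonyl)oct-6-ene; 7 (E)-4-chloro-2-methylbut-2-en-1-ol
Product: 8 (2E,6E,10R)-12-(tert-butyldimethylsilyloxy)-2,6,10-trimethyl-5-(phenylsulfonyl)dodeca-2,6-dien-1-ol (epimers at the sulfone carbon)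
Conditions: 5, n-BuLi, THF, −78 °C; then 7 as its lithium alkoxide (n-BuLi, THF, −78 °C), DMPU, −78 to 0 °C
Reagents that add atoms: none
Why: α-Alkylation of the sulfonyl-stabilised allyl anion by the primary allylic chloride (SN2, the classical terpenoid sulfone coupling) should form the C6–C7 bond with both alkene geometries intact; C7 is formed as an epimer mixture on purpose, since it becomes sp2 in step 12.

Step 6
Reactants: 8 (2E,6E,10R)-12-(tert-butyldimethylsilyloxy)-2,6,10-trimethyl-5-(phenylsulfonyl)dodeca-2,6-dien-1-ol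
Product: 9 (3R,6E,10E)-1-(tert-butyldimethylsilyloxy)-12-iodo-3,7,11-trimethyl-8-(phenylsulfonyl)dodeca-6,10-diene
Conditions: PPh3, I2, imidazole, CH2Cl2, 0 °C; used at once
Reagents that add atoms: iodine, II
Why: Appel-type iodination should convert the primary allylic alcohol into the iodide under neutral conditions that leave the allylic sulfone and the silyl ether alone; no stereocentre is formed.

Step 7
Reactants: 10 (R)-4-benzyloxazolidin-2-one; 11 2-(tert-butyldimethylsilyloxy)acetic acid
Product: 13 (R)-4-benzyl-3-[2-(tert-butyldimethylsilyloxy)acetyl]oxazolidin-2-one, via mixed pivalic anhydride 12 (not isolated)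
Conditions: 11, t-BuCOCl, Et3N, THF, −78 to 0 °C; then 10, n-BuLi, THF, −78 °C
Reagents that add atoms: pivaloyl chloride, CC(C)(C)C(=O)Cl (acyl group of 12 only)
Why: N-Acylation of the lithiated oxazolidinone by the mixed pivalic anhydride at its less hindered carbonyl is the standard preparation of Evans imides; the auxiliary stereocentre is untouched.

Step 8
Reactants: 9 (3R,6E,10E)-1-(tert-butyldimethylsilyloxy)-12-iodo-3,7,11-trimethyl-8-(phenylsulfonyl)dodeca-6,10-diene; 13 (R)-4-benzyl-3-[2-(tert-butyldimethylsilyloxy)acetyl]oxazolidin-2-one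
Product: 14 (R)-4-benzyl-3-[(2S,4E,8E,12R)-2,14-bis(tert-butyldimethylsilyloxy)-4,8,12-trimethyl-7-(phenylsulfonyl)tetradeca-4,8-dienoyl]oxazolidin-2-one
Conditions: 13 (2 equiv), NaN(SiMe3)2, THF, −78 °C; then 9, −78 to −45 °C
Reagents that add atoms: none
Why: Evans asymmetric alkylation of the chelated (Z)-sodium enolate of the glycolate imide with a reactive allylic iodide should form the C1–C2 bond on the face opposite the benzyl group, which sets C2 as S, while the weakly basic imide enolate leaves the sulfone α-proton in place.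

Step 9
Reactants: 14 (R)-4-benzyl-3-[(2S,4E,8E,12R)-2,14-bis(tert-butyldimethylsilyloxy)-4,8,12-trimethyl-7-(phenylsulfonyl)tetradeca-4,8-dienoyl]oxazolidin-2-one
Product: 15 (2S,4E,8E,12R)-2,14-bis(tert-butyldimethylsilyloxy)-4,8,12-trimethyl-7-(phenylsulfonyl)tetradeca-4,8-dienoic acid
Conditions: LiOH, H2O2, THF/H2O, 0 °C; Na2SO3; 1 M HCl to pH 3
Reagents that add atoms: hydrogen peroxide, OO (as LiOOH; supplies the hydroxyl oxygen of the acid)
Why: LiOOH hydrolysis attacks the exocyclic imide carbonyl selectively and should release the α-silyloxy acid without epimerising C2; the auxiliary 10 is recovered.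

Step 10
Reactants: 15 (2S,4E,8E,12R)-2,14-bis(tert-butyldimethylsilyloxy)-4,8,12-trimethyl-7-(phenylsulfonyl)tetradeca-4,8-dienoic acid; 16 potassium ethyl 2-methylmalonate
Product: 18 ethyl (4S,6E,10E,14R)-4,16-bis(tert-butyldimethylsilyloxy)-2,6,10,14-tetramethyl-3-oxo-9-(phenylsulfonyl)hexadeca-6,10-dienoate, via acyl imidazolide 17 (not isolated)
Conditions: CDI, THF, 25 °C; then 16, MgCl2, Et3N, MeCN, 25 to 40 °C; 1 M HCl work-up
Reagents that add atoms: 1,1'-carbonyldiimidazole, O=C(n1ccnc1)n1ccnc1 (imidazolyl group of 17 only)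
Why: Masamune–Brooks homologation (C-acylation of the magnesium enolate of the malonate half ester by the acyl imidazolide, then decarboxylation) should build the C3–C4 bond under nearly neutral conditions that spare C2; C4 is formed as an epimer mixture, which is irrelevant because C4 becomes a planar radical.

Step 11
Reactants: 18 ethyl (4S,6E,10E,14R)-4,16-bis(tert-butyldimethylsilyloxy)-2,6,10,14-tetramethyl-3-oxo-9-(phenylsulfonyl)hexadeca-6,10-dienoate
Product: 19 ethyl (4S,6E,10E,14R)-2-bromo-4,16-bis(tert-butyldimethylsilyloxy)-2,6,10,14-tetramethyl-3-oxo-9-(phenylsulfonyl)hexadeca-6,10-dienoate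
Conditions: NaH, THF, 0 °C; then N-bromosuccinimide, −78 to 0 °C
Reagents that add atoms: N-bromosuccinimide, O=C1CCC(=O)N1Br
Why: Electrophilic bromination of the sodium enolate of the β-keto ester (the only proton NaH removes) should give the tertiary α-bromide at C4 without touching the alkenes at −78 °C; both C4 epimers are acceptable.

Step 12
Reactants: 19 ethyl (4S,6E,10E,14R)-2-bromo-4,16-bis(tert-butyldimethylsilyloxy)-2,6,10,14-tetramethyl-3-oxo-9-(phenylsulfonyl)hexadeca-6,10-dienoate
Product: 20 ethyl (2S,4S,5S,9R,10S,13R)-2,15-bis(tert-butyldimethylsilyloxy)-3-oxolabd-7-en-19-oate (trans-decalin; ester on C4 axial and cis to the C10 methyl; C2 silyloxy group equatorial)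
Conditions: Et3B (2.5 equiv, slow addition), air (slow inlet), benzene (0.005 M; 19 added slowly), 25 °C; aqueous NaHCO3 work-up
Reagents that add atoms: none
Why: Proposed new method: Et3B and O2 give an ethyl radical that abstracts bromine from 19 to give the planar C4 1,3-dicarbonyl radical (both C4 epimers give the same radical), which closes ring A by 6-endo-trig attack on C5 of the C5=C10 alkene; the tertiary C10 radical then closes ring B by 6-endo-trig attack on C9 of the C8=C9 alkene, and the resulting tertiary C8 radical expels the phenylsulfonyl radical from C7 by β-scission (both C7 epimers converge), the sulfonyl radical being taken up by Et3B at boron to release the next ethyl radical. The closest known reactions are the Mn(OAc)3/Cu(OAc)2 oxidative and the Et3B/O2 atom-transfer bicyclisations of 2-substituted β-keto ester polyenes, which give trans-decalins with an axial ester, and radical allylation by addition–fragmentation of allylic sulfones with trialkylborane chain transfer; new here is an in-chain allylic sulfone as terminator of a polyene cascade. C4 is set by the radical conformer with anti carbonyl groups, which places the ester axial and the methyl equatorial; C5 and C10 follow from the chair–chair transition state of the (E)-C5=C10 alkene (trans fusion), and C9 from the (E)-C8=C9 alkene, which puts the side chain equatorial. The absolute sense is relayed from C2, the one stereocentre of ring A: the chair that keeps the C2 silyloxy group equatorial avoids a 1,3-diaxial clash with the axial ester on C4 and the axial methyl on C10, so the radical should add to a single face of C5=C10. The regioselectivity needed is the C7=C8 alkene over the C8=C9 and exocyclic isomers, and it is secured because the only β-leaving group of the C8 radical is the sulfonyl group on C7; slow addition at high dilution should keep bromine transfer to the C10 and C8 radicals and reduction of the C4 radical by Et3B behind cyclisation and fragmentation.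

Step 13
Reactants: 20 ethyl (2S,4S,5S,9R,10S,13R)-2,15-bis(tert-butyldimethylsilyloxy)-3-oxolabd-7-en-19-oate
Product: 21 (2S,4R,5S,9R,10S,13R)-2,15-bis(tert-butyldimethylsilyloxy)labd-7-ene-3,19-diol (C3 epimers)
Conditions: LiAlH4, THF, 0 to 25 °C
Reagents that add atoms: none
Why: LiAlH4 reduction of ketone and ester is needed only to bring C19 to the alcohol level; the C3 epimer mixture does not matter because C3 is reoxidised in step 14.

Step 14
Reactants: 21 (2S,4R,5S,9R,10S,13R)-2,15-bis(tert-butyldimethylsilyloxy)labd-7-ene-3,19-diol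
Product: 22 (2S,4R,5S,9R,10S,13R)-2,15-bis(tert-butyldimethylsilyloxy)-3-oxolabd-7-en-19-al
Conditions: Dess–Martin periodinane, NaHCO3, CH2Cl2, 0 to 25 °C
Reagents that add atoms: none
Why: Dess–Martin oxidation of both hydroxyl groups under buffered conditions should give the keto aldehyde, which cannot enolise at the quaternary C4.

Step 15
Reactants: 22 (2S,4R,5S,9R,10S,13R)-2,15-bis(tert-butyldimethylsilyloxy)-3-oxolabd-7-en-19-al
Product: 24 (2S,3R,4R,5S,9R,10S,13R)-2,15-bis(tert-butyldimethylsilyloxy)labd-7-ene-3,19-diol (C3 hydroxyl axial), via hydroxy ketone 23 (not isolated)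
Conditions: Me4NBH(OAc)3, MeCN/AcOH (1:1), −20 to 25 °C
Reagents that add atoms: none
Why: The triacetoxyborohydride reduces the aldehyde first, and the resulting axial C19 carbinol then binds boron and delivers hydride to the C3 ketone on the face that carries C19 through a six-membered chair (Evans–Saksena anti-selective directed reduction), which sets C3 with an axial hydroxyl, trans to C19 and cis to the C2 oxygen.

Step 16
Reactants: 24 (2S,3R,4R,5S,9R,10S,13R)-2,15-bis(tert-butyldimethylsilyloxy)labd-7-ene-3,19-diol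
Product: 25 (2S,3R,4R,5S,9R,10S,13R)-19-acetoxy-2,15-bis(tert-butyldimethylsilyloxy)labd-7-en-3-ol
Conditions: Ac2O (1.2 equiv), pyridine, CH2Cl2, 0 °C
Reagents that add atoms: acetic anhydride, CC(=O)OC(C)=O
Why: Acylation should be selective for the primary C19 hydroxyl because the axial C3 hydroxyl is flanked by quaternary C4 and the C2 silyl ether, and the acetate cannot migrate because O3 and C19 are trans-diaxial.

Step 17
Reactants: 25 (2S,3R,4R,5S,9R,10S,13R)-19-acetoxy-2,15-bis(tert-butyldimethylsilyloxy)labd-7-en-3-ol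
Product: 26 (2S,3R,4R,5S,9R,10S,13R)-19-acetoxy-2-(tert-butyldimethylsilyloxy)labd-7-ene-3,15-diol
Conditions: HF·pyridine, pyridine, THF, 0 °C
Reagents that add atoms: none
Why: Buffered HF·pyridine cleaves primary tert-butyldimethylsilyl ethers much faster than hindered secondary ones, which should unmask the C15 hydroxyl alone.

Step 18
Reactants: 26 (2S,3R,4R,5S,9R,10S,13R)-19-acetoxy-2-(tert-butyldimethylsilyloxy)labd-7-ene-3,15-diol
Product: 27 (2S,3R,4R,5S,9R,10S,13R)-19-acetoxy-3-hydroxy-2-(tert-butyldimethylsilyloxy)labd-7-en-15-oic acid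
Conditions: TEMPO (0.2 equiv), PhI(OAc)2 (2.5 equiv), MeCN/H2O (1:1), 25 °C
Reagents that add atoms: water, O
Why: TEMPO/PhI(OAc)2 oxidation (oxoammonium catalysis) is selective for primary alcohols, proceeds through the aldehyde hydrate to the acid, and should spare the trisubstituted alkene, the acetate and the hindered axial C3 hydroxyl.

Step 19
Reactants: 27 (2S,3R,4R,5S,9R,10S,13R)-19-acetoxy-3-hydroxy-2-(tert-butyldimethylsilyloxy)labd-7-en-15-oic acid
Product: 28 (2S,3R,4R,5S,9R,10S,13R)-19-acetoxy-2,3-dihydroxylabd-7-en-15-oic acid (target, CNP0164890.1)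
Conditions: aqueous HF (48 %), MeCN, 0 to 25 °C
Reagents that add atoms: none
Why: Acidic fluoride desilylation should free the C2 hydroxyl without hydrolysing or moving the C19 acetate, and gives the target.

Compound list
1 | (R)-citronellol | CC(C)=CCC[C@@H](C)CCO | starting material
2 | tert-butyldimethylsilyl ether of (R)-citronellol | CC(C)=CCC[C@@H](C)CCO[Si](C)(C)C(C)(C)C | intermediate
3 | (2E,6R)-8-(tert-butyldimethylsilyloxy)-2,6-dimethyloct-2-en-1-ol | OC/C(C)=C/CC[C@@H](C)CCO[Si](C)(C)C(C)(C)C | intermediate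
4 | (3R,6E)-8-bromo-1-(tert-butyldimethylsilyloxy)-3,7-dimethyloct-6-ene | BrC/C(C)=C/CC[C@@H](C)CCO[Si](C)(C)C(C)(C)C | intermediate (not isolated)
5 | (3R,6E)-1-(tert-butyldimethylsilyloxy)-3,7-dimethyl-8-(phenylsulfonyl)oct-6-ene | O=S(=O)(C/C(C)=C/CC[C@@H](C)CCO[Si](C)(C)C(C)(C)C)c1ccccc1 | intermediate
6 | 2-methyl-2-vinyloxirane (racemic) | CC1(C=C)CO1 | starting material
7 | (E)-4-chloro-2-methylbut-2-en-1-ol | OC/C(C)=C/CCl | intermediate
8 | (2E,6E,10R)-12-(tert-butyldimethylsilyloxy)-2,6,10-trimethyl-5-(phenylsulfonyl)dodeca-2,6-dien-1-ol (epimers at the sulfone carbon, labdane C7) | OC/C(C)=C/CC(S(=O)(=O)c1ccccc1)/C(C)=C/CC[C@@H](C)CCO[Si](C)(C)C(C)(C)C | intermediate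
9 | (3R,6E,10E)-1-(tert-butyldimethylsilyloxy)-12-iodo-3,7,11-trimethyl-8-(phenylsulfonyl)dodeca-6,10-diene (C7 epimers) | IC/C(C)=C/CC(S(=O)(=O)c1ccccc1)/C(C)=C/CC[C@@H](C)CCO[Si](C)(C)C(C)(C)C | intermediate
10 | (R)-4-benzyloxazolidin-2-one | O=C1OC[C@@H](Cc2ccccc2)N1 | starting material
11 | 2-(tert-butyldimethylsilyloxy)acetic acid | CC(C)(C)[Si](C)(C)OCC(=O)O | starting material
12 | 2-(tert-butyldimethylsilyloxy)acetic pivalic anhydride | CC(C)(C)[Si](C)(C)OCC(=O)OC(=O)C(C)(C)C | intermediate (not isolated)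
13 | (R)-4-benzyl-3-[2-(tert-butyldimethylsilyloxy)acetyl]oxazolidin-2-one | O=C1OC[C@@H](Cc2ccccc2)N1C(=O)CO[Si](C)(C)C(C)(C)C | intermediate
14 | (R)-4-benzyl-3-[(2S,4E,8E,12R)-2,14-bis(tert-butyldimethylsilyloxy)-4,8,12-trimethyl-7-(phenylsulfonyl)tetradeca-4,8-dienoyl]oxazolidin-2-one (C7 epimers) | O=C1OC[C@@H](Cc2ccccc2)N1C(=O)[C@@H](O[Si](C)(C)C(C)(C)C)C/C(C)=C/CC(S(=O)(=O)c1ccccc1)/C(C)=C/CC[C@@H](C)CCO[Si](C)(C)C(C)(C)C | intermediate
15 | (2S,4E,8E,12R)-2,14-bis(tert-butyldimethylsilyloxy)-4,8,12-trimethyl-7-(phenylsulfonyl)tetradeca-4,8-dienoic acid (C7 epimers) | OC(=O)[C@@H](O[Si](C)(C)C(C)(C)C)C/C(C)=C/CC(S(=O)(=O)c1ccccc1)/C(C)=C/CC[C@@H](C)CCO[Si](C)(C)C(C)(C)C | intermediate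
16 | potassium ethyl 2-methylmalonate (potassium 3-ethoxy-2-methyl-3-oxopropanoate) | CCOC(=O)C(C)C(=O)[O-].[K+] | starting material
17 | acyl imidazolide of 15 | O=C(n1ccnc1)[C@@H](O[Si](C)(C)C(C)(C)C)C/C(C)=C/CC(S(=O)(=O)c1ccccc1)/C(C)=C/CC[C@@H](C)CCO[Si](C)(C)C(C)(C)C | intermediate (not isolated)
18 | ethyl (4S,6E,10E,14R)-4,16-bis(tert-butyldimethylsilyloxy)-2,6,10,14-tetramethyl-3-oxo-9-(phenylsulfonyl)hexadeca-6,10-dienoate (epimers at C2 and C9 of the chain, labdane C4 and C7) | CCOC(=O)C(C)C(=O)[C@@H](O[Si](C)(C)C(C)(C)C)C/C(C)=C/CC(S(=O)(=O)c1ccccc1)/C(C)=C/CC[C@@H](C)CCO[Si](C)(C)C(C)(C)C | intermediate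
19 | ethyl (4S,6E,10E,14R)-2-bromo-4,16-bis(tert-butyldimethylsilyloxy)-2,6,10,14-tetramethyl-3-oxo-9-(phenylsulfonyl)hexadeca-6,10-dienoate (epimers at labdane C4 and C7) | CCOC(=O)C(C)(Br)C(=O)[C@@H](O[Si](C)(C)C(C)(C)C)C/C(C)=C/CC(S(=O)(=O)c1ccccc1)/C(C)=C/CC[C@@H](C)CCO[Si](C)(C)C(C)(C)C | intermediate
20 | ethyl (2S,4S,5S,9R,10S,13R)-2,15-bis(tert-butyldimethylsilyloxy)-3-oxolabd-7-en-19-oate | CCOC(=O)[C@@]1(C)[C@H]2CC=C(C)[C@@H](CC[C@@H](C)CCO[Si](C)(C)C(C)(C)C)[C@]2(C)C[C@H](O[Si](C)(C)C(C)(C)C)C1=O | intermediate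
21 | (2S,4R,5S,9R,10S,13R)-2,15-bis(tert-butyldimethylsilyloxy)labd-7-ene-3,19-diol (C3 epimers) | OC[C@@]1(C)[C@H]2CC=C(C)[C@@H](CC[C@@H](C)CCO[Si](C)(C)C(C)(C)C)[C@]2(C)C[C@H](O[Si](C)(C)C(C)(C)C)C1O | intermediate
22 | (2S,4R,5S,9R,10S,13R)-2,15-bis(tert-butyldimethylsilyloxy)-3-oxolabd-7-en-19-al | O=C[C@@]1(C)[C@H]2CC=C(C)[C@@H](CC[C@@H](C)CCO[Si](C)(C)C(C)(C)C)[C@]2(C)C[C@H](O[Si](C)(C)C(C)(C)C)C1=O | intermediate
23 | (2S,4R,5S,9R,10S,13R)-2,15-bis(tert-butyldimethylsilyloxy)-19-hydroxylabd-7-en-3-one | OC[C@@]1(C)[C@H]2CC=C(C)[C@@H](CC[C@@H](C)CCO[Si](C)(C)C(C)(C)C)[C@]2(C)C[C@H](O[Si](C)(C)C(C)(C)C)C1=O | intermediate (not isolated)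
24 | (2S,3R,4R,5S,9R,10S,13R)-2,15-bis(tert-butyldimethylsilyloxy)labd-7-ene-3,19-diol | OC[C@@]1(C)[C@H]2CC=C(C)[C@@H](CC[C@@H](C)CCO[Si](C)(C)C(C)(C)C)[C@]2(C)C[C@H](O[Si](C)(C)C(C)(C)C)[C@@H]1O | intermediate
25 | (2S,3R,4R,5S,9R,10S,13R)-19-acetoxy-2,15-bis(tert-butyldimethylsilyloxy)labd-7-en-3-ol | CC(=O)OC[C@@]1(C)[C@H]2CC=C(C)[C@@H](CC[C@@H](C)CCO[Si](C)(C)C(C)(C)C)[C@]2(C)C[C@H](O[Si](C)(C)C(C)(C)C)[C@@H]1O | intermediate
26 | (2S,3R,4R,5S,9R,10S,13R)-19-acetoxy-2-(tert-butyldimethylsilyloxy)labd-7-ene-3,15-diol | CC(=O)OC[C@@]1(C)[C@H]2CC=C(C)[C@@H](CC[C@@H](C)CCO)[C@]2(C)C[C@H](O[Si](C)(C)C(C)(C)C)[C@@H]1O | intermediate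
27 | (2S,3R,4R,5S,9R,10S,13R)-19-acetoxy-3-hydroxy-2-(tert-butyldimethylsilyloxy)labd-7-en-15-oic acid | CC(=O)OC[C@@]1(C)[C@H]2CC=C(C)[C@@H](CC[C@@H](C)CC(=O)O)[C@]2(C)C[C@H](O[Si](C)(C)C(C)(C)C)[C@@H]1O | intermediate
28 | (2S,3R,4R,5S,9R,10S,13R)-19-acetoxy-2,3-dihydroxylabd-7-en-15-oic acid (CNP0164890.1) | CC(=O)OC[C@@]1(C)[C@H]2CC=C(C)[C@@H](CC[C@@H](C)CC(=O)O)[C@]2(C)C[C@H](O)[C@@H]1O | target

Total step count: 19 (steps 4 and 7 prepare the two side fragments).
Longest linear sequence: 17 steps from (R)-citronellol 1 (steps 1, 2, 3, 5, 6, 8–19).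

Steps most likely to fail

Step 12 (proposed new method). The chain may leak: bromine transfer to the C10 or C8 radical, or reduction of the C4 radical by Et3B, may outrun ring closure and fragmentation. The freed sulfonyl radical may also add reversibly to the allylic sulfone of unreacted 19 and scramble its position and geometry, or the facial bias from C2 may be too small. The fallback uses known reactions only, removing the sulfone before cyclisation and placing the alkene afterwards. Acid 15 is treated with LiBHEt3 and catalytic PdCl2(dppp) in THF at 0 °C, a known reductive cleavage of allylic sulfones that keeps alkene position and geometry, to give the sulfone-free acid F1. Activation with CDI gives its acyl imidazolide F2, which with 16, MgCl2 and Et3N (as in step 10) gives the sulfone-free β-keto ester F3. The known oxidative bicyclisation with Mn(OAc)3·2H2O and Cu(OAc)2·H2O in AcOH at 25 °C (ring A then ring B, both 6-endo, with the C8 radical oxidised by Cu(OAc)2 to the exocyclic alkene) should give the exo-methylene keto ester F4. Hydrogen-atom-transfer isomerisation with catalytic Co(salen)Cl and PhSiH3 in benzene should then move the exocyclic alkene to C7=C8 by abstraction of the less hindered C7 hydrogen, which returns to 20.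

Step 8. The sodium enolate of the silyloxyacetyl imide may decay (silyl transfer between its oxygens, ketene loss) before it is alkylated, because the iodide is the limiting partner. The fallback changes to the 4-methoxybenzyl ether series and exchanges the protecting group later. Lithiated 10 is acylated with (4-methoxybenzyloxy)acetyl chloride to give the 4-methoxybenzyl glycolate imide F5. Its sodium enolate (NaN(SiMe3)2, THF, −78 °C) is alkylated with 9 to give the alkylated imide F6. DDQ in CH2Cl2/pH 7 buffer removes the benzyl-type ether to give the α-hydroxy imide F7, and TBSOTf with 2,6-lutidine at −78 °C returns to 14.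

Step 15. Hydride may attack the C3 ketone intermolecularly from the open face before the C19 alkoxyborohydride forms, or the formyl group of 22 may be lost during steps 14 and 15, so that the C3 configuration or C19 itself is lost. The fallback is a reagent-controlled reduction without the redox detour, starting from 20. KBH(s-Bu)3 in THF at −78 °C should attack the C3 ketone along the equatorial trajectory and give the axial hydroxy ester F8, and LiAlH4 in THF then reduces the ester and returns to 24.

Further compounds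
F1 | step 12 | (2S,4E,8E,12R)-2,14-bis(tert-butyldimethylsilyloxy)-4,8,12-trimethyltetradeca-4,8-dienoic acid | OC(=O)[C@@H](O[Si](C)(C)C(C)(C)C)C/C(C)=C/CC/C(C)=C/CC[C@@H](C)CCO[Si](C)(C)C(C)(C)C
F2 | step 12 | acyl imidazolide of F1 | O=C(n1ccnc1)[C@@H](O[Si](C)(C)C(C)(C)C)C/C(C)=C/CC/C(C)=C/CC[C@@H](C)CCO[Si](C)(C)C(C)(C)C
F3 | step 12 | ethyl (4S,6E,10E,14R)-4,16-bis(tert-butyldimethylsilyloxy)-2,6,10,14-tetramethyl-3-oxohexadeca-6,10-dienoate (C2 epimers) | CCOC(=O)C(C)C(=O)[C@@H](O[Si](C)(C)C(C)(C)C)C/C(C)=C/CC/C(C)=C/CC[C@@H](C)CCO[Si](C)(C)C(C)(C)C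
F4 | step 12 | ethyl (2S,4S,5S,9R,10S,13R)-2,15-bis(tert-butyldimethylsilyloxy)-3-oxolabd-8(17)-en-19-oate | CCOC(=O)[C@@]1(C)[C@H]2CCC(=C)[C@@H](CC[C@@H](C)CCO[Si](C)(C)C(C)(C)C)[C@]2(C)C[C@H](O[Si](C)(C)C(C)(C)C)C1=O
F5 | step 8 | (R)-4-benzyl-3-[2-(4-methoxybenzyloxy)acetyl]oxazolidin-2-one | O=C1OC[C@@H](Cc2ccccc2)N1C(=O)COCc1ccc(OC)cc1
F6 | step 8 | (R)-4-benzyl-3-[(2S,4E,8E,12R)-14-(tert-butyldimethylsilyloxy)-2-(4-methoxybenzyloxy)-4,8,12-trimethyl-7-(phenylsulfonyl)tetradeca-4,8-dienoyl]oxazolidin-2-one | O=C1OC[C@@H](Cc2ccccc2)N1C(=O)[C@@H](OCc1ccc(OC)cc1)C/C(C)=C/CC(S(=O)(=O)c1ccccc1)/C(C)=C/CC[C@@H](C)CCO[Si](C)(C)C(C)(C)C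
F7 | step 8 | (R)-4-benzyl-3-[(2S,4E,8E,12R)-14-(tert-butyldimethylsilyloxy)-2-hydroxy-4,8,12-trimethyl-7-(phenylsulfonyl)tetradeca-4,8-dienoyl]oxazolidin-2-one | O=C1OC[C@@H](Cc2ccccc2)N1C(=O)[C@@H](O)C/C(C)=C/CC(S(=O)(=O)c1ccccc1)/C(C)=C/CC[C@@H](C)CCO[Si](C)(C)C(C)(C)C
F8 | step 15 | ethyl (2S,3R,4S,5S,9R,10S,13R)-2,15-bis(tert-butyldimethylsilyloxy)-3-hydroxylabd-7-en-19-oate | CCOC(=O)[C@@]1(C)[C@H]2CC=C(C)[C@@H](CC[C@@H](C)CCO[Si](C)(C)C(C)(C)C)[C@]2(C)C[C@H](O[Si](C)(C)C(C)(C)C)[C@@H]1O
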